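## The problem

The target 15 is a cis-fused γ-lactone/tetrahydrofuran, numbered here as a 3,7-dioxabicyclo[3.3.0]octan-8-one: C1 and C5 at the ring fusion, C2 carrying the 3,4-dihydroxyphenyl ring, O3, C4H2, C6 carrying the 4-hydroxy-3,5-dimethoxyphenyl ring, O7 and the carbonyl C8; the configuration is 1R,2S,5S,6S. The four stereocentres are contiguous, and H1, H2, H5 and H6 all lie on the convex face, so both aryl groups point into the concave face; this is the most crowded diastereomer and cannot be reached or repaired by equilibration at C2 or C6. C1 and C5 are locked to each other by the cis fusion, whereas C2 and C6 are benzylic, oxygen-substituted and para to phenolic oxygen: acid ionises them, base opens them (O3 is β to the lactone carbonyl, and a para-phenoxide can expel O3 or the C8 carboxylate), and prolonged hydrogenolysis cleaves them. The catechol is also air-sensitive at high pH, so the phenols must travel protected and be released under neutral conditions. Because every ring hydrogen is on one face, a flat precursor with C6 as its only stereocentre could pass its configuration to C1, C2 and C5 by syn addition of hydrogen. Such a precursor exists: the ring O3–C2–C1–C5–C4, with an aryl group on C2, the carboxyl carbon C8 on C1 and the oxygenated benzylic carbon C6 on C5, is the tetrahydro form of a 2-aryl-4-acylfuran-3-carboxylate, and this 2,3,4-pattern is what a Feist–Benary annulation of a β-keto ester with a 3-halo-1,2-dione delivers.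

## Retrosynthesis

**15 ⇒ 14 (O–benzyl bonds).** No skeletal bond is cut: the three phenols of 15 are traced to the tribenzyl ether 14. Benzyl is preferred to silyl or acetal groups because it survives NaH, lithium amide, SeO2 and the HBr released on bromination, and because it leaves under neutral hydrogenolysis, which exposes neither C2 nor C6 to acid or to a phenoxide. The forward step must cleave three aryl benzyl ethers faster than the two cyclic benzylic C–O bonds.

**14 ⇒ 13 (C1–H, C2–H, C5–H).** Removing the hydrogens at C1, C2 and C5 restores the furan of 13. This is preferred to any C–C or C–O cut of the saturated bicycle, each of which would leave two or three stereocentres to be controlled separately, whereas the all-cis pattern is what syn delivery of hydrogen to one face of a flat ring produces. Precursor 13 has one stereocentre instead of four. The forward reaction must add two equivalents of hydrogen to the face opposite the C6 aryl group without cleaving C6–O7.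

**13 ⇒ 11 (O7–C8 and C6–H).** Opening the lactone and raising C6 to the ketone level gives the achiral keto ester 11, by way of the hydroxy ester 12. A carbonyl arylation at C6 would need a different furan and an enantioselective aryl transfer, whereas the ketone is what the annulation delivers, and reduction of an aryl ketone flanked by an ortho ester, followed by lactonisation, is the established route to 3-arylphthalides. The forward step must tell the ester-flanked furyl group from the unhindered aryl group and close the ring without acid.

**11 ⇒ 4 + 9 (C1–C5 and O3–C4).** Cutting these two furan bonds gives the β-keto ester 4 and the bromo dione 9, with the hydroxydihydrofuran 10 between them. Against a Paal–Knorr cut at C2–O3 or stepwise substitution of a preformed furan, this cut divides the molecule into halves of equal size, one aryl ring each, and uses the natural polarity of both: the nucleophilic carbon of 4 is C1 and the most electrophilic carbon of 9 is C5. The forward reaction must give aldol addition at C5 before alkylation at C4.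

**4 ⇒ 2 + 3; 2 ⇒ 1 (C1–C8; O–benzyl).** The ester carbon C8 is removed as dimethyl carbonate 3, leaving the benzylated methyl ketone 2, which comes from commercial 3,4-dihydroxyacetophenone 1. A crossed Claisen condensation with a non-enolisable carbonate is the shortest entry to an aryl β-keto ester and asks only for a base-stable phenol protection.

**9 ⇒ 8 ⇒ 7 ⇒ 6 ⇒ 5 (C4–Br; C5=O; C4–C5; O–benzyl).** The bromide of 9 is removed to give dione 8, the C5 carbonyl is taken back to the methylene of propiophenone 7, the C4 methyl group is cut off to give the acetophenone 6, and debenzylation leads to commercial acetosyringone 5. Each cut is a single standard operation, and the only enolisable position of 8 is the carbon that must carry bromine.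

## Roads not taken

**Alternative 1:** The cut is C1–C5 and O7–C8, leading to the acyclic epoxy nitrile A1, in which C2, C5 and C6 are already stereogenic. In the forward step KN(SiMe3)2 would deprotonate C1, the carbanion would open the trans-epoxide at C5 with inversion (5-exo), the C6 alkoxide would add to the nitrile, and aqueous acid would hydrolyse the imidate to the lactone A2, which is the same compound as 14.
- Merits: three of the four stereocentres come from reliable asymmetric reactions, the opening is stereospecific and only the cis-fused imidate can form. The configuration therefore does not rest on a facial selectivity that is still to be shown, and in stereochemical certainty this road is better than the chosen one.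
- Weak points: the carbanion at C1 is β to the benzylic oxygen O3, so expulsion of that alkoxide competes directly with cyclisation. The epoxide carbon C6 is benzylic to an electron-rich ring and invites 6-endo opening. A1 itself needs an asymmetric epoxidation, an enantioselective carbonyl reduction and an etherification of a base-sensitive alcohol, which makes two asymmetric steps and a longer sequence.
- Comparison: the chosen plan sets against the better stereochemical pedigree a key step free of stereochemistry and fragile anions, achiral intermediates up to 11, and a single asymmetric operation.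

**Alternative 2:** The cut is C1–C2. Rh2(OAc)4 would convert the α-diazo lactone A3 into a carbenoid at C1, which inserts into a benzylic C–H bond next to the ether oxygen and closes the tetrahydrofuran ring to give the tris-silyl ether A4.
- Merits: the C–H bond is doubly activated, the cis fusion follows by construction, and the ring is closed in one catalytic step. The silyl groups leave with fluoride, so the hydrogenolysis risk of the chosen plan's last step is absent; on that point the alternative is better.
- Weak points: A3 must carry the C6 aryl group cis to the C5 side chain, the less stable lactone diastereomer, and needs its own stereoselective sequence and a diazo transfer. The configuration at C2 rests on a choice between two diastereotopic hydrogens, and the target needs the more hindered outcome. The electron-rich silyloxyarenes and the ether oxygen offer the carbenoid arene addition and oxonium ylide pathways. The route is linear and longer.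
- Comparison: the chosen plan sets against it convergence and a C2 configuration that follows from syn addition and ring fusion; it concedes the cleaner final deprotection.

**Alternative 3:** The cuts are C5–C6, C1–C8 and C8–O7. Ni(cod)2 with a chiral N-heterocyclic carbene would couple the alkyne A5 and the aldehyde A6 to an oxanickelacyclopentene, and insertion of carbon monoxide A7 with reductive elimination would give the butenolide A8.
- Merits: this is the most convergent road, with C6 set by the catalyst and C2 brought in ready-made with A5 instead of being created by hydrogenation; in that respect it is better than the chosen plan.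
- Weak points: zerovalent nickel is readily sequestered by A7. The regiochemistry of the metallacycle is not biased, because both alkyne termini carry a silyloxy-substituted carbon. The catalyst must also override the existing centre of A5.
- Endgame: a tetrasubstituted butenolide would still have to be hydrogenated anti to the C6 aryl group, with an allylic, benzylic silyloxy group at C2 exposed to cleavage, and then desilylated and closed at O3–C4.
- Comparison: the hydrogenation uncertainty is of the same kind as in the chosen plan, which sets against the higher convergence an established key reaction and a three-step endgame.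

Key step: step 7

Assumption: the (S,S)-TsDPEN ligand is assigned to the (R)-carbinol in step 8 by analogy with ortho-substituted diaryl ketones, where the unhindered aryl ring takes the position that phenyl takes in acetophenone; should the sense prove opposite, the (R,R)-ligand is used and nothing else changes.

## Route

Step 1
Reactants: 1 3,4-dihydroxyacetophenone
Product: 2 1-[3,4-bis(benzyloxy)phenyl]ethan-1-one
Conditions: BnBr (2.3 equiv), K2CO3, DMF, 60 °C
Reagents that add atoms: benzyl bromide, BrCc1ccccc1
Why: Williamson ether synthesis; K2CO3 deprotonates both phenols but not the ketone, and the phenoxides displace bromide from benzyl bromide; no stereocentre is involved.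

Step 2
Reactants: 2 1-[3,4-bis(benzyloxy)phenyl]ethan-1-one; 3 dimethyl carbonate
Product: 4 methyl 3-[3,4-bis(benzyloxy)phenyl]-3-oxopropanoate
Conditions: NaH (2.2 equiv), (MeO)2CO (excess), THF, reflux; then aq. HCl, 0 °C
Reagents that add atoms: none
Why: Crossed Claisen condensation; the sodium enolate of the methyl ketone is acylated by the non-enolisable carbonate, and deprotonation of the product β-keto ester drives the reaction and prevents double acylation; this introduces C8.

Step 3
Reactants: 5 acetosyringone
Product: 6 1-[4-(benzyloxy)-3,5-dimethoxyphenyl]ethan-1-one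
Conditions: BnBr (1.2 equiv), K2CO3, DMF, 60 °C
Reagents that add atoms: benzyl bromide, BrCc1ccccc1
Why: Williamson ether synthesis on the acidic, doubly ortho-substituted phenol; a polar aprotic solvent and mild heating overcome the flanking methoxy groups.

Step 4
Reactants: 6 1-[4-(benzyloxy)-3,5-dimethoxyphenyl]ethan-1-one
Product: 7 1-[4-(benzyloxy)-3,5-dimethoxyphenyl]propan-1-one
Conditions: LiN(i-Pr)2 (1.05 equiv), THF, −78 °C; MeI (1.1 equiv), −78 to 0 °C
Reagents that add atoms: iodomethane, CI
Why: Alkylation of the kinetic lithium enolate of a methyl ketone; adding the ketone to a slight excess of amide base at −78 °C and limiting MeI should restrain proton exchange and double methylation; this forms the C4–C5 bond.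

Step 5
Reactants: 7 1-[4-(benzyloxy)-3,5-dimethoxyphenyl]propan-1-one
Product: 8 1-[4-(benzyloxy)-3,5-dimethoxyphenyl]propane-1,2-dione
Conditions: SeO2 (1.2 equiv), 1,4-dioxane/H2O, 100 °C
Reagents that add atoms: selenium dioxide SeO2, O=[Se]=O
Why: Riley oxidation; SeO2 oxidises the methylene group activated by the aryl ketone to the 1,2-dione through the enol, and benzyl and methyl ethers are inert to it.

Step 6
Reactants: 8 1-[4-(benzyloxy)-3,5-dimethoxyphenyl]propane-1,2-dione
Product: 9 1-[4-(benzyloxy)-3,5-dimethoxyphenyl]-3-bromopropane-1,2-dione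
Conditions: CuBr2 (2.1 equiv), EtOAc/CHCl3 (1:1), reflux
Reagents that add atoms: copper dibromide CuBr2, [Cu+2].[Br-].[Br-]
Why: α-Bromination of a ketone with CuBr2 through its copper-bound enol; the terminal methyl group is the only enolisable position of 8 and the acyl-deactivated arene should not be brominated; 9 is used crude because 3-halo-1,2-diones are base- and light-sensitive.

Step 7
Reactants: 4 methyl 3-[3,4-bis(benzyloxy)phenyl]-3-oxopropanoate; 9 1-[4-(benzyloxy)-3,5-dimethoxyphenyl]-3-bromopropane-1,2-dione
Product: 11 methyl 4-[4-(benzyloxy)-3,5-dimethoxybenzoyl]-2-[3,4-bis(benzyloxy)phenyl]furan-3-carboxylate, via hydroxydihydrofuran 10 (not isolated)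
Conditions: K2CO3 (1.2 equiv), THF, 0 °C to rt, slow addition of 9; then TsOH·H2O (10 mol %), toluene, 70 °C
Reagents that add atoms: none
Why: K2CO3 generates the stabilised enolate of 4, whose carbon C1 adds to the central carbonyl C5 of 9 (aldol, C1–C5); proton transfer from the still acidic C1–H regenerates an enolate, and its ketone-derived oxygen O3 displaces bromide at C4 (O3–C4) to give the hydroxydihydrofuran 10. This ring closure is 5-exo-tet; C-alkylation from C1 would be a 3-exo closure to a cyclopropane and is not expected. Catalytic TsOH then ionises the tertiary C5–OH, assisted by the enol ether, and loss of a C4 proton aromatises the ring to 11. The closest known reaction type is the Feist–Benary furan synthesis of β-keto esters with bromopyruvate-type 3-halo-1,2-dicarbonyl compounds, run in its interrupted form and completed by acid dehydration. No stereocentre is carried forward: the carbinol carbon of 10 forms racemic and is destroyed on aromatisation. The step needs aldol addition at C5 to precede alkylation at C4, because the reverse order would end in the 2,3,5-substituted furan, and it needs attack at C5 and not at C6. Both are secured by the substrate: C5 is a 1,2-dione carbonyl further activated by the α-bromine and not conjugated to the electron-rich arene, so it should outpace both the aryl ketone and SN2 attack by the hindered enolate, and only the C5 adduct can reach the bromide through a five-membered transition state.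

Step 8
Reactants: 11 methyl 4-[4-(benzyloxy)-3,5-dimethoxybenzoyl]-2-[3,4-bis(benzyloxy)phenyl]furan-3-carboxylate
Product: 13 (3R)-3-[4-(benzyloxy)-3,5-dimethoxyphenyl]-6-[3,4-bis(benzyloxy)phenyl]-1H,3H-furo[3,4-c]furan-1-one, via hydroxy ester 12 (not isolated)
Conditions: RuCl(p-cymene)[(S,S)-TsDPEN] (2 mol %), HCO2H/Et3N (5:2), DMF, 40 °C; then DBU (10 mol %), toluene, 50 °C
Reagents that add atoms: none
Why: Noyori–Ikariya asymmetric transfer hydrogenation of an aryl ketone with lactonisation, as in 3-arylphthalide synthesis from 2-aroylbenzoates; the planar aryl ring should take the site stabilised by the CH/π contact with p-cymene and the twisted, ester-flanked furyl ring the alkyl site, which with the (S,S)-ligand should give the (R)-carbinol 12 and so sets C6; the hydroxyl then closes onto the neighbouring methyl ester (5-exo-trig) under catalytic amidine base, avoiding acid that could ionise the doubly benzylic carbinol.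

Step 9
Reactants: 13 (3R)-3-[4-(benzyloxy)-3,5-dimethoxyphenyl]-6-[3,4-bis(benzyloxy)phenyl]-1H,3H-furo[3,4-c]furan-1-one
Product: 14 (3S,3aS,6S,6aR)-3-[4-(benzyloxy)-3,5-dimethoxyphenyl]-6-[3,4-bis(benzyloxy)phenyl]tetrahydro-1H,3H-furo[3,4-c]furan-1-one
Conditions: H2 (5 bar), 5% Rh/Al2O3, EtOAc, rt, stopped after uptake of 2 equiv
Reagents that add atoms: none
Why: Heterogeneous hydrogenation of a polysubstituted furan to the all-cis tetrahydrofuran; 13 is planar except at C6, whose aryl group blocks one face, so the bicycle should bind to the metal through the face of H6, syn addition to the C4=C5 enol ether puts H5 cis to H6, the cis fusion then dictates H1, and syn addition across C1=C2 places H2 on the same face (1R,2S,5S; the descriptor at C6 changes from R to S only because C5 loses priority on saturation); Rh on Al2O3 in a neutral aprotic solvent reduces furans without cleaving benzyl ethers or benzylic C–O bonds.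

Step 10
Reactants: 14 (3S,3aS,6S,6aR)-3-[4-(benzyloxy)-3,5-dimethoxyphenyl]-6-[3,4-bis(benzyloxy)phenyl]tetrahydro-1H,3H-furo[3,4-c]furan-1-one
Product: 15 (3S,3aS,6S,6aR)-6-(3,4-dihydroxyphenyl)-3-(4-hydroxy-3,5-dimethoxyphenyl)tetrahydro-1H,3H-furo[3,4-c]furan-1-one
Conditions: H2 (1 bar), 10% Pd/C, EtOAc, rt, stopped after uptake of 3 equiv
Reagents that add atoms: none
Why: Hydrogenolysis of aryl benzyl ethers on Pd; the medium is neutral and aprotic, so C2 and C6 are neither ionised nor exposed to phenoxide, and aryl benzyl ethers should cleave much faster than the cyclic benzylic C2–O3 and C6–O7 bonds.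

## Compound list

1 | 3,4-dihydroxyacetophenone | CC(=O)c1ccc(O)c(O)c1 | starting material
2 | 1-[3,4-bis(benzyloxy)phenyl]ethan-1-one | CC(=O)c1ccc(OCc2ccccc2)c(OCc2ccccc2)c1 | intermediate
3 | dimethyl carbonate | COC(=O)OC | starting material
4 | methyl 3-[3,4-bis(benzyloxy)phenyl]-3-oxopropanoate | COC(=O)CC(=O)c1ccc(OCc2ccccc2)c(OCc2ccccc2)c1 | intermediate
5 | acetosyringone, 1-(4-hydroxy-3,5-dimethoxyphenyl)ethan-1-one | CC(=O)c1cc(OC)c(O)c(OC)c1 | starting material
6 | 1-[4-(benzyloxy)-3,5-dimethoxyphenyl]ethan-1-one | CC(=O)c1cc(OC)c(OCc2ccccc2)c(OC)c1 | intermediate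
7 | 1-[4-(benzyloxy)-3,5-dimethoxyphenyl]propan-1-one | CCC(=O)c1cc(OC)c(OCc2ccccc2)c(OC)c1 | intermediate
8 | 1-[4-(benzyloxy)-3,5-dimethoxyphenyl]propane-1,2-dione | CC(=O)C(=O)c1cc(OC)c(OCc2ccccc2)c(OC)c1 | intermediate
9 | 1-[4-(benzyloxy)-3,5-dimethoxyphenyl]-3-bromopropane-1,2-dione | BrCC(=O)C(=O)c1cc(OC)c(OCc2ccccc2)c(OC)c1 | intermediate
10 | methyl 4-[4-(benzyloxy)-3,5-dimethoxybenzoyl]-2-[3,4-bis(benzyloxy)phenyl]-4-hydroxy-4,5-dihydrofuran-3-carboxylate (racemic, not isolated) | COC(=O)C1=C(OCC1(O)C(=O)c1cc(OC)c(OCc2ccccc2)c(OC)c1)c1ccc(OCc2ccccc2)c(OCc2ccccc2)c1 | intermediate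
11 | methyl 4-[4-(benzyloxy)-3,5-dimethoxybenzoyl]-2-[3,4-bis(benzyloxy)phenyl]furan-3-carboxylate | COC(=O)c1c(C(=O)c2cc(OC)c(OCc3ccccc3)c(OC)c2)coc1-c1ccc(OCc2ccccc2)c(OCc2ccccc2)c1 | intermediate
12 | methyl 4-{(R)-[4-(benzyloxy)-3,5-dimethoxyphenyl](hydroxy)methyl}-2-[3,4-bis(benzyloxy)phenyl]furan-3-carboxylate (not isolated) | COc1cc([C@@H](O)c2coc(-c3ccc(OCc4ccccc4)c(OCc4ccccc4)c3)c2C(=O)OC)cc(OC)c1OCc1ccccc1 | intermediate
13 | (3R)-3-[4-(benzyloxy)-3,5-dimethoxyphenyl]-6-[3,4-bis(benzyloxy)phenyl]-1H,3H-furo[3,4-c]furan-1-one | COc1cc([C@H]2OC(=O)c3c2coc3-c2ccc(OCc3ccccc3)c(OCc3ccccc3)c2)cc(OC)c1OCc1ccccc1 | intermediate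
14 | (3S,3aS,6S,6aR)-3-[4-(benzyloxy)-3,5-dimethoxyphenyl]-6-[3,4-bis(benzyloxy)phenyl]tetrahydro-1H,3H-furo[3,4-c]furan-1-one (all four ring hydrogens cis) | COc1cc([C@H]2OC(=O)[C@@H]3[C@H]2CO[C@@H]3c2ccc(OCc3ccccc3)c(OCc3ccccc3)c2)cc(OC)c1OCc1ccccc1 | intermediate
15 | (3S,3aS,6S,6aR)-6-(3,4-dihydroxyphenyl)-3-(4-hydroxy-3,5-dimethoxyphenyl)tetrahydro-1H,3H-furo[3,4-c]furan-1-one | COc1cc([C@H]2OC(=O)[C@@H]3[C@H]2CO[C@@H]3c2ccc(O)c(O)c2)cc(OC)c1O | target

## Step count and least certain steps

Total step count: 10 (steps 1–2 to 4, steps 3–6 to 9, steps 7–10 after convergence). Longest linear sequence: 8 steps (steps 3 to 10, from 5).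

**Step 7 (key step).** The most likely failure is direct SN2 alkylation of the enolate carbon by the very reactive bromomethyl ketone before the aldol addition, which after cyclodehydration would lead to the 2,3,5-substituted furan. Base-induced decomposition of the bromo dione is the second risk.
The fallback sets out from 4 and returns at 11; it forms the C5–C6 bond after the furan and needs no bromo dione.
- The annulation is run with commercial ethyl bromopyruvate, the standard Feist–Benary partner of β-keto esters, to give 4-ethyl 3-methyl 2-[3,4-bis(benzyloxy)phenyl]furan-3,4-dicarboxylate F1.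
- The C4 ethyl ester, less hindered and not deactivated as a vinylogous carbonate, is saponified selectively (LiOH, 1 equiv, THF/H2O, 0 °C) to 5-[3,4-bis(benzyloxy)phenyl]-4-(methoxycarbonyl)furan-3-carboxylic acid F2.
- Coupling with MeNHOMe·HCl (EDC·HCl, i-Pr2NEt) gives the Weinreb amide methyl 2-[3,4-bis(benzyloxy)phenyl]-4-[methoxy(methyl)carbamoyl]furan-3-carboxylate F3.
- In parallel, commercial 4-bromo-2,6-dimethoxyphenol is benzylated to 2-(benzyloxy)-5-bromo-1,3-dimethoxybenzene F4 and converted with Mg in THF into [4-(benzyloxy)-3,5-dimethoxyphenyl]magnesium bromide F5, which adds once to F3 at −20 °C to give 11.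

**Step 9.** The most likely failure is slow saturation of the tetrasubstituted, ester-conjugated C1=C2 bond, so that ring hydrogenation of the benzyl groups and hydrogenolysis at C6–O7 compete under the pressure then required. Incomplete face selectivity in the first addition is the second risk.
The fallback sets out from 11 and returns at 15; it replaces the benzyl ethers by silyl ethers before any reduction.
- BCl3 with pentamethylbenzene (CH2Cl2, −78 °C) gives methyl 2-(3,4-dihydroxyphenyl)-4-(4-hydroxy-3,5-dimethoxybenzoyl)furan-3-carboxylate F6.
- TBSCl/imidazole (DMF) gives methyl 2-{3,4-bis[(tert-butyldimethylsilyl)oxy]phenyl}-4-{4-[(tert-butyldimethylsilyl)oxy]-3,5-dimethoxybenzoyl}furan-3-carboxylate F7.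
- The transfer hydrogenation and lactonisation of step 8 give (3R)-6-{3,4-bis[(tert-butyldimethylsilyl)oxy]phenyl}-3-{4-[(tert-butyldimethylsilyl)oxy]-3,5-dimethoxyphenyl}-1H,3H-furo[3,4-c]furan-1-one F8.
- Hydrogenation over Rh/Al2O3, now free of benzyl rings and open to higher pressure, gives the all-cis tris(tert-butyldimethylsilyl) ether of 15 F9.
- Bu4NF buffered with AcOH (THF, 0 °C) releases 15.

**Step 8.** The most likely failure is insufficient discrimination between the two aryl-type groups, giving low enantioselectivity. Slow lactonisation, because the furan-fused five-membered lactone is more strained than a phthalide, is the second risk.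
The fallback sets out from 11 and returns at 13. Reduction with NaBH4 (THF/MeOH, 0 °C) and the same base-mediated ring closure give racemic 3-[4-(benzyloxy)-3,5-dimethoxyphenyl]-6-[3,4-bis(benzyloxy)phenyl]-1H,3H-furo[3,4-c]furan-1-one F10. Its enantiomers are separated by preparative chromatography on a chiral stationary phase, and the (3R)-enantiomer is 13.

**Step 10.** The most likely failure is over-reduction: once the para-phenols are free, hydrogenolysis of the benzylic C2–O3 and C6–O7 bonds can set in before the last benzyl ether is gone.
The fallback goes from 14 directly to 15 by a non-reductive Lewis-acid debenzylation, BCl3 with pentamethylbenzene as benzyl cation scavenger (CH2Cl2, −78 °C), quenched cold to avoid ionisation at C2 and C6; no new compound arises (F0).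

**Step 6.** The most likely failures are over-bromination to the dibromide, ring bromination of the dimethoxyarene, and loss of the hindered 4-O-benzyl group to the HBr that is released.
The fallback sets out from 8 and returns at 9 under neutral conditions. TMSOTf/Et3N (CH2Cl2, 0 °C) gives 1-[4-(benzyloxy)-3,5-dimethoxyphenyl]-2-[(trimethylsilyl)oxy]prop-2-en-1-one F11, which is brominated with NBS (THF, −78 °C) to give 9.

## Further compounds

F1 | step 7 | 4-ethyl 3-methyl 2-[3,4-bis(benzyloxy)phenyl]furan-3,4-dicarboxylate | CCOC(=O)c1coc(-c2ccc(OCc3ccccc3)c(OCc3ccccc3)c2)c1C(=O)OC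
F2 | step 7 | 5-[3,4-bis(benzyloxy)phenyl]-4-(methoxycarbonyl)furan-3-carboxylic acid | OC(=O)c1coc(-c2ccc(OCc3ccccc3)c(OCc3ccccc3)c2)c1C(=O)OC
F3 | step 7 | methyl 2-[3,4-bis(benzyloxy)phenyl]-4-[methoxy(methyl)carbamoyl]furan-3-carboxylate | CON(C)C(=O)c1coc(-c2ccc(OCc3ccccc3)c(OCc3ccccc3)c2)c1C(=O)OC
F4 | step 7 | 2-(benzyloxy)-5-bromo-1,3-dimethoxybenzene | COc1cc(Br)cc(OC)c1OCc1ccccc1
F5 | step 7 | [4-(benzyloxy)-3,5-dimethoxyphenyl]magnesium bromide | COc1cc([Mg]Br)cc(OC)c1OCc1ccccc1
F6 | step 9 | methyl 2-(3,4-dihydroxyphenyl)-4-(4-hydroxy-3,5-dimethoxybenzoyl)furan-3-carboxylate | COC(=O)c1c(C(=O)c2cc(OC)c(O)c(OC)c2)coc1-c1ccc(O)c(O)c1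
F7 | step 9 | methyl 2-{3,4-bis[(tert-butyldimethylsilyl)oxy]phenyl}-4-{4-[(tert-butyldimethylsilyl)oxy]-3,5-dimethoxybenzoyl}furan-3-carboxylate | COC(=O)c1c(C(=O)c2cc(OC)c(O[Si](C)(C)C(C)(C)C)c(OC)c2)coc1-c1ccc(O[Si](C)(C)C(C)(C)C)c(O[Si](C)(C)C(C)(C)C)c1
F8 | step 9 | (3R)-6-{3,4-bis[(tert-butyldimethylsilyl)oxy]phenyl}-3-{4-[(tert-butyldimethylsilyl)oxy]-3,5-dimethoxyphenyl}-1H,3H-furo[3,4-c]furan-1-one | COc1cc([C@H]2OC(=O)c3c2coc3-c2ccc(O[Si](C)(C)C(C)(C)C)c(O[Si](C)(C)C(C)(C)C)c2)cc(OC)c1O[Si](C)(C)C(C)(C)C
F9 | step 9 | (3S,3aS,6S,6aR)-6-{3,4-bis[(tert-butyldimethylsilyl)oxy]phenyl}-3-{4-[(tert-butyldimethylsilyl)oxy]-3,5-dimethoxyphenyl}tetrahydro-1H,3H-furo[3,4-c]furan-1-one | COc1cc([C@H]2OC(=O)[C@@H]3[C@H]2CO[C@@H]3c2ccc(O[Si](C)(C)C(C)(C)C)c(O[Si](C)(C)C(C)(C)C)c2)cc(OC)c1O[Si](C)(C)C(C)(C)C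
F10 | step 8 | racemic 3-[4-(benzyloxy)-3,5-dimethoxyphenyl]-6-[3,4-bis(benzyloxy)phenyl]-1H,3H-furo[3,4-c]furan-1-one | COc1cc(C2OC(=O)c3c2coc3-c2ccc(OCc3ccccc3)c(OCc3ccccc3)c2)cc(OC)c1OCc1ccccc1
F0 | step 10 | none | none
F11 | step 6 | 1-[4-(benzyloxy)-3,5-dimethoxyphenyl]-2-[(trimethylsilyl)oxy]prop-2-en-1-one | C=C(O[Si](C)(C)C)C(=O)c1cc(OC)c(OCc2ccccc2)c(OC)c1
A1 | alternative 1 | (3S)-3-[3,4-bis(benzyloxy)phenyl]-3-{[(2R,3R)-3-[4-(benzyloxy)-3,5-dimethoxyphenyl]oxiran-2-yl]methoxy}propanenitrile | COc1cc([C@H]2O[C@@H]2CO[C@@H](CC#N)c2ccc(OCc3ccccc3)c(OCc3ccccc3)c2)cc(OC)c1OCc1ccccc1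
A2 | alternative 1 | tri-O-benzyl ether of the target (identical with 14) | COc1cc([C@H]2OC(=O)[C@@H]3[C@H]2CO[C@@H]3c2ccc(OCc3ccccc3)c(OCc3ccccc3)c2)cc(OC)c1OCc1ccccc1
A3 | alternative 2 | (4S,5S)-4-[({3,4-bis[(tert-butyldimethylsilyl)oxy]phenyl}methoxy)methyl]-5-{4-[(tert-butyldimethylsilyl)oxy]-3,5-dimethoxyphenyl}-3-diazooxolan-2-one | COc1cc([C@H]2OC(=O)C(=[N+]=[N-])[C@H]2COCc2ccc(O[Si](C)(C)C(C)(C)C)c(O[Si](C)(C)C(C)(C)C)c2)cc(OC)c1O[Si](C)(C)C(C)(C)C
A4 | alternative 2 | tris(tert-butyldimethylsilyl) ether of the target | COc1cc([C@H]2OC(=O)[C@@H]3[C@H]2CO[C@@H]3c2ccc(O[Si](C)(C)C(C)(C)C)c(O[Si](C)(C)C(C)(C)C)c2)cc(OC)c1O[Si](C)(C)C(C)(C)C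
A5 | alternative 3 | (R)-1-[3,4-bis(benzyloxy)phenyl]but-2-yne-1,4-diol bis(tert-butyldimethylsilyl) ether | CC(C)(C)[Si](C)(C)OCC#C[C@H](O[Si](C)(C)C(C)(C)C)c1ccc(OCc2ccccc2)c(OCc2ccccc2)c1
A6 | alternative 3 | 4-(benzyloxy)-3,5-dimethoxybenzaldehyde | COc1cc(C=O)cc(OC)c1OCc1ccccc1
A7 | alternative 3 | carbon monoxide | [C-]#[O+]
A8 | alternative 3 | (5R)-5-[4-(benzyloxy)-3,5-dimethoxyphenyl]-3-{(R)-[3,4-bis(benzyloxy)phenyl][(tert-butyldimethylsilyl)oxy]methyl}-4-{[(tert-butyldimethylsilyl)oxy]methyl}furan-2(5H)-one | O=C1O[C@H](c2cc(OC)c(OCc3ccccc3)c(OC)c2)C(CO[Si](C)(C)C(C)(C)C)=C1[C@H](O[Si](C)(C)C(C)(C)C)c1ccc(OCc2ccccc2)c(OCc2ccccc2)c1
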